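**Retrosynthetic overview**
1. Target 29 ⇐ cleavage of eight methyl ethers ⇐ Heck coupling at C6 of chloride 25 with 2,4-dimethoxystyrene (the stilbene is made last, after all photochemistry).
2. Ring A: O1–C2 by decarboxylative C–O closure of redox-active ester 24; C3–C6' by Rh-catalysed enantioselective addition of ring-B boronic acid 17 to 7-chloro-5-methoxycoumarin 6.
3. Ring B: O1'–C2' by the same closure of 15; C3' by Rh-catalysed addition of 3,5-dimethoxyphenylboronic acid to the same coumarin 6.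
4. Feature used: each five-membered ring (O1–C2–C3–C3a–C7a and its primed twin) is a 3,4-diaryl-dihydrocoumarin that has lost its lactone carbonyl carbon. C3/C3' is coumarin C4, C2/C2' is coumarin C3, O1/O1' is the lactone oxygen, and the inter-unit bond C3–C6' is one more coumarin arylation with ring B as aryl donor.
5. Order of ring formation: lactone of 6 → ring B (16) → second lactone (18) → ring A (25).

Key step: step 9

Remark (assumption): the target is read as (2S,3S,2'S,3'S), both dihydrobenzofurans trans. Unprimed locants are the styryl-bearing unit A, primed locants unit B. Compounds 12–15 and 21–24 are treated as mixtures of epimers at the carbon that becomes C2'/C2 and are drawn without a descriptor there, because that centre becomes planar in the ring closure. TBS = tert-butyldimethylsilyl.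

**Step 1**
Reactants: 1 1-chloro-3,5-dimethoxybenzene
Product: 3 4-chloro-2,6-dimethoxybenzaldehyde, via 4-chloro-2,6-dimethoxyphenyllithium 2 (not isolated)
Conditions: n-BuLi, TMEDA, Et2O, 0 °C; DMF, 0 °C → rt; aq. NH4Cl
Reagents that add atoms: N,N-dimethylformamide, CN(C)C=O (formyl group of 3); n-butyllithium, [Li]CCCC (lithium of 2 only)
Why: Directed ortho-lithiation should take place at C4, the position flanked by both methoxy groups (cooperative coordination, and no aryne can form because the carbanion is not ortho to chlorine), and DMF then formylates it, whereas Vilsmeier formylation would give the unwanted 2-chloro isomer.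

**Step 2**
Reactants: 3 4-chloro-2,6-dimethoxybenzaldehyde
Product: 4 4-chloro-2-hydroxy-6-methoxybenzaldehyde
Conditions: BCl3 (1.1 equiv), CH2Cl2, −78 → 0 °C; H2O
Reagents that add atoms: none
Why: Chelation-controlled Lewis-acid ether cleavage, in which BCl3 held between the carbonyl and one ortho methoxy oxygen removes a single methyl group and the resulting boron chelate protects the second.

**Step 3**
Reactants: 4 4-chloro-2-hydroxy-6-methoxybenzaldehyde
Product: 6 7-chloro-5-methoxycoumarin, via hydroxycinnamate ester 5 (not isolated)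
Conditions: Ph3P=CHCO2Et, PhNEt2, 210 °C
Reagents that add atoms: ethyl (triphenylphosphoranylidene)acetate, CCOC(=O)C=P(c1ccccc1)(c1ccccc1)c1ccccc1
Why: Wittig olefination followed by thermal E/Z isomerisation and lactonisation with loss of ethanol is the standard coumarin synthesis from salicylaldehydes and fixes the chloro/methoxy pattern without regiochemical ambiguity.

**Step 4**
Reactants: 6 7-chloro-5-methoxycoumarin; 7 3,5-dimethoxyphenylboronic acid
Product: 8 (4S)-7-chloro-4-(3,5-dimethoxyphenyl)-5-methoxychroman-2-one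
Conditions: Rh(acac)(C2H4)2 (3 mol%), (S)-SEGPHOS, 7 (4 equiv), dioxane/H2O 10:1, 60 °C
Reagents that add atoms: none
Why: Hayashi–Miyaura asymmetric 1,4-addition, in which the aryl–rhodium(bisphosphine) species inserts the C3=C4 bond on one enantioface (catalyst control) and sets C4, the future C3', as S; the (S)-ligand is chosen because the (R)-ligand is known to give (R)-4-arylchroman-2-ones from simple coumarins and the CIP ranking at C4 is the same here.

**Step 5**
Reactants: 8 (4S)-7-chloro-4-(3,5-dimethoxyphenyl)-5-methoxychroman-2-one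
Product: 10 tert-butyl (3S)-3-[2-(TBS-oxy)-4-chloro-6-methoxyphenyl]-3-(3,5-dimethoxyphenyl)propanoate, via potassium phenoxide 9 (not isolated)
Conditions: KOtBu (1.1 equiv), THF/t-BuOH, −40 → 0 °C; TBSCl, DMF, 0 °C → rt
Reagents that add atoms: potassium tert-butoxide, CC(C)(C)[O-].[K+]; tert-butyldimethylsilyl chloride, CC(C)(C)[Si](C)(C)Cl
Why: Alkoxide transesterification of the aryl ester (driven by release of the much less basic phenoxide) followed by O-silylation of that phenoxide in the same flask, so the hydroxy ester never has the chance to relactonise, while the C3–H is not acidic enough to be touched.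

**Step 6**
Reactants: 10 tert-butyl (3S)-3-[2-(TBS-oxy)-4-chloro-6-methoxyphenyl]-3-(3,5-dimethoxyphenyl)propanoate; 11 4-bromoanisole
Product: 12 tert-butyl (2RS,3S)-3-[2-(TBS-oxy)-4-chloro-6-methoxyphenyl]-3-(3,5-dimethoxyphenyl)-2-(4-methoxyphenyl)propanoate
Conditions: LiHMDS (2.3 equiv), Pd(dba)2 (3 mol%), P(t-Bu)3, toluene, rt
Reagents that add atoms: none
Why: Palladium-catalysed α-arylation of a tert-butyl ester (Buchwald–Hartwig-type arylation), in which oxidative addition to the aryl bromide at room temperature should outpace insertion into the substrate's own C–Cl bond, and the new C2 centre need not be controlled because it becomes planar in step 9.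

**Step 7**
Reactants: 12 tert-butyl (2RS,3S)-3-[2-(TBS-oxy)-4-chloro-6-methoxyphenyl]-3-(3,5-dimethoxyphenyl)-2-(4-methoxyphenyl)propanoate
Product: 14 (2RS,3S)-3-[2-(TBS-oxy)-4-chloro-6-methoxyphenyl]-3-(3,5-dimethoxyphenyl)-2-(4-methoxyphenyl)propanoic acid, via trimethylsilyl ester 13 (not isolated)
Conditions: TMSOTf, 2,6-lutidine, CH2Cl2, 0 °C → rt; pH 5 buffer
Reagents that add atoms: trimethylsilyl trifluoromethanesulfonate, C[Si](C)(C)OS(=O)(=O)C(F)(F)F (silyl group of 13 only; no reagent atom remains in 14)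
Why: Silyl-triflate cleavage of a tert-butyl ester (loss of isobutene from the O-silylated ester, then hydrolysis on work-up) is used because it spares the aryl silyl ether, which basic saponification of a simple alkyl ester would not.

**Step 8**
Reactants: 14 (2RS,3S)-3-[2-(TBS-oxy)-4-chloro-6-methoxyphenyl]-3-(3,5-dimethoxyphenyl)-2-(4-methoxyphenyl)propanoic acid
Product: 15 1,3-dioxoisoindolin-2-yl (2RS,3S)-3-[2-(TBS-oxy)-4-chloro-6-methoxyphenyl]-3-(3,5-dimethoxyphenyl)-2-(4-methoxyphenyl)propanoate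
Conditions: N-hydroxyphthalimide, DIC, DMAP (10 mol%), CH2Cl2, 0 °C → rt
Reagents that add atoms: N-hydroxyphthalimide, O=C1c2ccccc2C(=O)N1O
Why: Carbodiimide (Steglich-type) esterification gives the redox-active ester, and because the phenol is still silylated it cannot lactonise onto the activated carbonyl.

**Step 9**
Reactants: 15 1,3-dioxoisoindolin-2-yl (2RS,3S)-3-[2-(TBS-oxy)-4-chloro-6-methoxyphenyl]-3-(3,5-dimethoxyphenyl)-2-(4-methoxyphenyl)propanoate
Product: 16 (2S,3S)-6-chloro-3-(3,5-dimethoxyphenyl)-4-methoxy-2-(4-methoxyphenyl)-2,3-dihydro-1-benzofuran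
Conditions: fac-Ir(ppy)3 (1 mol%), MeCN (degassed, dilute), blue LEDs, rt; aq. NaHCO3
Reagents that add atoms: none
Why: Proposed new method: Excited fac-Ir(ppy)3 transfers an electron to the N-acyloxyphthalimide, which fragments to CO2, phthalimide anion and the C2' radical; because this radical is 4-methoxybenzylic the Ir(IV) state oxidises it to the quinone-methide-like cation, the ortho silyloxy oxygen adds to C2', and phthalimide anion strips the silyl group from the resulting silyloxonium ion. The closest known reaction type is the photoredox radical–polar crossover decarboxylative etherification of benzylic redox-active esters with free alcohols (the photochemical counterpart of the Hofer–Moest reaction); an aryl silyl ether as the internal oxygen nucleophile has not been shown in this manifold, although silyl ethers are established traps for benzylic and oxocarbenium cations with loss of silicon. Ring B closes by O1'–C2' bond formation in a 5-exo-trig mode, the cationic C2'–aryl π-system lying outside the new ring. C2' is created from a planar cation, so both C2 epimers of 15 converge, and the C3' centre from step 4 directs the closure: the 4-methoxyphenyl group should take the face opposite to the 3,5-dimethoxyphenyl group and give the trans (2S,3S) isomer, which is also the more stable one. The step needs O-capture to beat loss of the C3' proton, attack by phthalimide nitrogen and lactonisation; the five-membered intramolecular delivery and the non-basic medium favour capture, the silyl group keeps the phenol from attacking the activated ester before CO2 is lost, and the Ir(IV) state is too weak an oxidant to touch the methoxyarenes.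

**Step 10**
Reactants: 16 (2S,3S)-6-chloro-3-(3,5-dimethoxyphenyl)-4-methoxy-2-(4-methoxyphenyl)-2,3-dihydro-1-benzofuran
Product: 17 [(2S,3S)-3-(3,5-dimethoxyphenyl)-4-methoxy-2-(4-methoxyphenyl)-2,3-dihydro-1-benzofuran-6-yl]boronic acid
Conditions: B2(OH)4, XPhos Pd G2 (2 mol%), XPhos, KOAc, EtOH, 80 °C
Reagents that add atoms: tetrahydroxydiboron, OB(O)B(O)O
Why: Palladium-catalysed Miyaura-type borylation of an aryl chloride with tetrahydroxydiboron gives the boronic acid directly under weakly basic conditions that leave the benzylic aryl ether and both stereocentres untouched.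

**Step 11**
Reactants: 17 ring-B boronic acid; 6 7-chloro-5-methoxycoumarin
Product: 18 (4S)-7-chloro-4-[(2S,3S)-3-(3,5-dimethoxyphenyl)-4-methoxy-2-(4-methoxyphenyl)-2,3-dihydro-1-benzofuran-6-yl]-5-methoxychroman-2-one
Conditions: Rh(acac)(C2H4)2 (5 mol%), (S)-SEGPHOS, 6 (3 equiv), dioxane/H2O 10:1, 60 °C
Reagents that add atoms: none
Why: Second Hayashi–Miyaura 1,4-addition, now with the coumarin in excess, in which the boron-bearing C6' has two free ortho positions and the same meta,meta-dioxygenation as the aryl group transferred in step 4, and the chiral catalyst rather than the remote C2'/C3' centres should fix the new centre, the future C3, as S.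

**Step 12**
Reactants: 18 second lactone
Product: 20 tert-butyl (3S)-3-[2-(TBS-oxy)-4-chloro-6-methoxyphenyl]-3-[(2S,3S)-3-(3,5-dimethoxyphenyl)-4-methoxy-2-(4-methoxyphenyl)-2,3-dihydro-1-benzofuran-6-yl]propanoate, via potassium phenoxide 19 (not isolated)
Conditions: KOtBu (1.1 equiv), THF/t-BuOH, −40 → 0 °C; TBSCl, DMF, 0 °C → rt
Reagents that add atoms: potassium tert-butoxide, CC(C)(C)[O-].[K+]; tert-butyldimethylsilyl chloride, CC(C)(C)[Si](C)(C)Cl
Why: Same alkoxide transesterification and in-flask silylation as in step 5, under which the dihydrobenzofuran of ring B has no hydrogen acidic enough to react.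

**Step 13**
Reactants: 20 tert-butyl ester of step 12; 11 4-bromoanisole
Product: 21 tert-butyl (2RS,3S)-3-[2-(TBS-oxy)-4-chloro-6-methoxyphenyl]-3-[(2S,3S)-3-(3,5-dimethoxyphenyl)-4-methoxy-2-(4-methoxyphenyl)-2,3-dihydro-1-benzofuran-6-yl]-2-(4-methoxyphenyl)propanoate
Conditions: LiHMDS (2.3 equiv), Pd(dba)2 (3 mol%), P(t-Bu)3, toluene, rt
Reagents that add atoms: none
Why: Same palladium-catalysed ester α-arylation as in step 6, again selective for the aryl bromide over the internal aryl chloride and again leaving an uncontrolled C2 centre that step 16 makes planar.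

**Step 14**
Reactants: 21 α-arylated tert-butyl ester
Product: 23 (2RS,3S)-3-[2-(TBS-oxy)-4-chloro-6-methoxyphenyl]-3-[(2S,3S)-3-(3,5-dimethoxyphenyl)-4-methoxy-2-(4-methoxyphenyl)-2,3-dihydro-1-benzofuran-6-yl]-2-(4-methoxyphenyl)propanoic acid, via trimethylsilyl ester 22 (not isolated)
Conditions: TMSOTf, 2,6-lutidine, CH2Cl2, 0 °C → rt; pH 5 buffer
Reagents that add atoms: trimethylsilyl trifluoromethanesulfonate, C[Si](C)(C)OS(=O)(=O)C(F)(F)F (silyl group of 22 only; no reagent atom remains in 23)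
Why: Same silyl-triflate cleavage of the tert-butyl ester as in step 7, kept buffered by lutidine so that no protic acid is present to ionise the C2'–O1' bond of ring B.

**Step 15**
Reactants: 23 carboxylic acid of step 14
Product: 24 1,3-dioxoisoindolin-2-yl (2RS,3S)-3-[2-(TBS-oxy)-4-chloro-6-methoxyphenyl]-3-[(2S,3S)-3-(3,5-dimethoxyphenyl)-4-methoxy-2-(4-methoxyphenyl)-2,3-dihydro-1-benzofuran-6-yl]-2-(4-methoxyphenyl)propanoate
Conditions: N-hydroxyphthalimide, DIC, DMAP (10 mol%), CH2Cl2, 0 °C → rt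
Reagents that add atoms: N-hydroxyphthalimide, O=C1c2ccccc2C(=O)N1O
Why: Same carbodiimide (Steglich-type) esterification as in step 8, with the silyl ether again preventing lactonisation.

**Step 16**
Reactants: 24 redox-active ester of step 15
Product: 25 (2S,3S)-6-chloro-3-[(2S,3S)-3-(3,5-dimethoxyphenyl)-4-methoxy-2-(4-methoxyphenyl)-2,3-dihydro-1-benzofuran-6-yl]-4-methoxy-2-(4-methoxyphenyl)-2,3-dihydro-1-benzofuran
Conditions: fac-Ir(ppy)3 (1 mol%), MeCN (degassed, dilute), blue LEDs, rt; aq. NaHCO3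
Reagents that add atoms: none
Why: Proposed new method: as in step 9, photoinduced electron transfer to the redox-active ester releases CO2 and phthalimide anion, the 4-methoxybenzylic C2 radical is oxidised by Ir(IV) to the cation and the ortho silyloxy oxygen closes ring A (O1–C2, 5-exo-trig) with silyl transfer to phthalimide, the bulky ring-B aryl group at C3 (set in step 11) forcing the 4-methoxyphenyl group trans (2S), the closest known reaction type again being the radical–polar crossover decarboxylative etherification of benzylic redox-active esters with alcohols.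

**Step 17**
Reactants: 26 2,4-dimethoxybenzaldehyde
Product: 27 2,4-dimethoxystyrene
Conditions: Ph3PCH3Br, KOtBu, THF, 0 °C → rt
Reagents that add atoms: methyltriphenylphosphonium bromide, C[P+](c1ccccc1)(c1ccccc1)c1ccccc1.[Br-]
Why: Wittig methylenation of an aromatic aldehyde with the non-stabilised ylide made in the flask.

**Step 18**
Reactants: 25 bis-dihydrobenzofuran chloride; 27 2,4-dimethoxystyrene
Product: 28 (2S,3S)-6-[(E)-2-(2,4-dimethoxyphenyl)ethenyl]-3-[(2S,3S)-3-(3,5-dimethoxyphenyl)-4-methoxy-2-(4-methoxyphenyl)-2,3-dihydro-1-benzofuran-6-yl]-4-methoxy-2-(4-methoxyphenyl)-2,3-dihydro-1-benzofuran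
Conditions: Pd2(dba)3 (2.5 mol%), P(t-Bu)3·HBF4, Cy2NMe, dioxane, 110 °C
Reagents that add atoms: none
Why: Mizoroki–Heck reaction of an unactivated aryl chloride under bulky-trialkylphosphine palladium catalysis, in which arylation of the terminal alkene carbon and syn β-hydride elimination give the E-stilbene, placed after both photochemical steps because a stilbene would be isomerised by the photocatalyst.

**Step 19**
Reactants: 28 octamethyl ether
Product: 29 target, 4-[(E)-2-[(2S,3S)-3-[(2S,3S)-3-(3,5-dihydroxyphenyl)-4-hydroxy-2-(4-hydroxyphenyl)-2,3-dihydro-1-benzofuran-6-yl]-4-hydroxy-2-(4-hydroxyphenyl)-2,3-dihydro-1-benzofuran-6-yl]ethenyl]benzene-1,3-diol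
Conditions: BBr3 (excess), CH2Cl2, −78 °C → rt, dark; MeOH, then H2O
Reagents that add atoms: none
Why: Boron tribromide cleavage of aryl methyl ethers, the usual last step for permethylated oligostilbenes, should keep the four stereocentres and the E-alkene because both trans rings are the thermodynamically preferred isomers and the C6 styryl group is too far from C2 to trap a transiently ring-opened cation.

**Compound list**
1 | 1-chloro-3,5-dimethoxybenzene | COc1cc(Cl)cc(OC)c1 | starting material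
2 | 4-chloro-2,6-dimethoxyphenyllithium | [Li]c1c(OC)cc(Cl)cc1OC | intermediate
3 | 4-chloro-2,6-dimethoxybenzaldehyde | COc1cc(Cl)cc(OC)c1C=O | intermediate
4 | 4-chloro-2-hydroxy-6-methoxybenzaldehyde | COc1cc(Cl)cc(O)c1C=O | intermediate
5 | ethyl (E)-3-(4-chloro-2-hydroxy-6-methoxyphenyl)prop-2-enoate | CCOC(=O)/C=C/c1c(O)cc(Cl)cc1OC | intermediate
6 | 7-chloro-5-methoxy-2H-chromen-2-one | COc1cc(Cl)cc2oc(=O)ccc12 | intermediate
7 | 3,5-dimethoxyphenylboronic acid | COc1cc(cc(OC)c1)B(O)O | starting material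
8 | (4S)-7-chloro-4-(3,5-dimethoxyphenyl)-5-methoxychroman-2-one | O=C1C[C@@H](c2cc(OC)cc(OC)c2)c2c(OC)cc(Cl)cc2O1 | intermediate
9 | potassium 5-chloro-2-[(1S)-3-tert-butoxy-1-(3,5-dimethoxyphenyl)-3-oxopropyl]-3-methoxyphenolate | CC(C)(C)OC(=O)C[C@H](c1c(OC)cc(Cl)cc1[O-])c1cc(OC)cc(OC)c1.[K+] | intermediate
10 | tert-butyl (3S)-3-[2-(tert-butyldimethylsilyloxy)-4-chloro-6-methoxyphenyl]-3-(3,5-dimethoxyphenyl)propanoate | CC(C)(C)OC(=O)C[C@H](c1c(OC)cc(Cl)cc1O[Si](C)(C)C(C)(C)C)c1cc(OC)cc(OC)c1 | intermediate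
11 | 4-bromoanisole | COc1ccc(Br)cc1 | starting material
12 | tert-butyl (2RS,3S)-3-[2-(tert-butyldimethylsilyloxy)-4-chloro-6-methoxyphenyl]-3-(3,5-dimethoxyphenyl)-2-(4-methoxyphenyl)propanoate | CC(C)(C)OC(=O)C(c1ccc(OC)cc1)[C@H](c1c(OC)cc(Cl)cc1O[Si](C)(C)C(C)(C)C)c1cc(OC)cc(OC)c1 | intermediate
13 | trimethylsilyl (2RS,3S)-3-[2-(tert-butyldimethylsilyloxy)-4-chloro-6-methoxyphenyl]-3-(3,5-dimethoxyphenyl)-2-(4-methoxyphenyl)propanoate | C[Si](C)(C)OC(=O)C(c1ccc(OC)cc1)[C@H](c1c(OC)cc(Cl)cc1O[Si](C)(C)C(C)(C)C)c1cc(OC)cc(OC)c1 | intermediate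
14 | (2RS,3S)-3-[2-(tert-butyldimethylsilyloxy)-4-chloro-6-methoxyphenyl]-3-(3,5-dimethoxyphenyl)-2-(4-methoxyphenyl)propanoic acid | OC(=O)C(c1ccc(OC)cc1)[C@H](c1c(OC)cc(Cl)cc1O[Si](C)(C)C(C)(C)C)c1cc(OC)cc(OC)c1 | intermediate
15 | 1,3-dioxoisoindolin-2-yl (2RS,3S)-3-[2-(tert-butyldimethylsilyloxy)-4-chloro-6-methoxyphenyl]-3-(3,5-dimethoxyphenyl)-2-(4-methoxyphenyl)propanoate | O=C(ON1C(=O)c2ccccc2C1=O)C(c1ccc(OC)cc1)[C@H](c1c(OC)cc(Cl)cc1O[Si](C)(C)C(C)(C)C)c1cc(OC)cc(OC)c1 | intermediate
16 | (2S,3S)-6-chloro-3-(3,5-dimethoxyphenyl)-4-methoxy-2-(4-methoxyphenyl)-2,3-dihydro-1-benzofuran | Clc1cc(OC)c2c(c1)O[C@H](c1ccc(OC)cc1)[C@H]2c1cc(OC)cc(OC)c1 | intermediate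
17 | [(2S,3S)-3-(3,5-dimethoxyphenyl)-4-methoxy-2-(4-methoxyphenyl)-2,3-dihydro-1-benzofuran-6-yl]boronic acid | OB(O)c1cc(OC)c2c(c1)O[C@H](c1ccc(OC)cc1)[C@H]2c1cc(OC)cc(OC)c1 | intermediate
18 | (4S)-7-chloro-4-[(2S,3S)-3-(3,5-dimethoxyphenyl)-4-methoxy-2-(4-methoxyphenyl)-2,3-dihydro-1-benzofuran-6-yl]-5-methoxychroman-2-one | O=C1C[C@@H](c2cc(OC)c3c(c2)O[C@H](c2ccc(OC)cc2)[C@H]3c2cc(OC)cc(OC)c2)c2c(OC)cc(Cl)cc2O1 | intermediate
19 | potassium 5-chloro-2-[(1S)-3-tert-butoxy-1-[(2S,3S)-3-(3,5-dimethoxyphenyl)-4-methoxy-2-(4-methoxyphenyl)-2,3-dihydro-1-benzofuran-6-yl]-3-oxopropyl]-3-methoxyphenolate | CC(C)(C)OC(=O)C[C@H](c1c(OC)cc(Cl)cc1[O-])c1cc(OC)c2c(c1)O[C@H](c1ccc(OC)cc1)[C@H]2c1cc(OC)cc(OC)c1.[K+] | intermediate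
20 | tert-butyl (3S)-3-[2-(tert-butyldimethylsilyloxy)-4-chloro-6-methoxyphenyl]-3-[(2S,3S)-3-(3,5-dimethoxyphenyl)-4-methoxy-2-(4-methoxyphenyl)-2,3-dihydro-1-benzofuran-6-yl]propanoate | CC(C)(C)OC(=O)C[C@H](c1c(OC)cc(Cl)cc1O[Si](C)(C)C(C)(C)C)c1cc(OC)c2c(c1)O[C@H](c1ccc(OC)cc1)[C@H]2c1cc(OC)cc(OC)c1 | intermediate
21 | tert-butyl (2RS,3S)-3-[2-(tert-butyldimethylsilyloxy)-4-chloro-6-methoxyphenyl]-3-[(2S,3S)-3-(3,5-dimethoxyphenyl)-4-methoxy-2-(4-methoxyphenyl)-2,3-dihydro-1-benzofuran-6-yl]-2-(4-methoxyphenyl)propanoate | CC(C)(C)OC(=O)C(c1ccc(OC)cc1)[C@H](c1c(OC)cc(Cl)cc1O[Si](C)(C)C(C)(C)C)c1cc(OC)c2c(c1)O[C@H](c1ccc(OC)cc1)[C@H]2c1cc(OC)cc(OC)c1 | intermediate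
22 | trimethylsilyl ester corresponding to 21 | C[Si](C)(C)OC(=O)C(c1ccc(OC)cc1)[C@H](c1c(OC)cc(Cl)cc1O[Si](C)(C)C(C)(C)C)c1cc(OC)c2c(c1)O[C@H](c1ccc(OC)cc1)[C@H]2c1cc(OC)cc(OC)c1 | intermediate
23 | (2RS,3S)-3-[2-(tert-butyldimethylsilyloxy)-4-chloro-6-methoxyphenyl]-3-[(2S,3S)-3-(3,5-dimethoxyphenyl)-4-methoxy-2-(4-methoxyphenyl)-2,3-dihydro-1-benzofuran-6-yl]-2-(4-methoxyphenyl)propanoic acid | OC(=O)C(c1ccc(OC)cc1)[C@H](c1c(OC)cc(Cl)cc1O[Si](C)(C)C(C)(C)C)c1cc(OC)c2c(c1)O[C@H](c1ccc(OC)cc1)[C@H]2c1cc(OC)cc(OC)c1 | intermediate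
24 | 1,3-dioxoisoindolin-2-yl ester of 23 | O=C(ON1C(=O)c2ccccc2C1=O)C(c1ccc(OC)cc1)[C@H](c1c(OC)cc(Cl)cc1O[Si](C)(C)C(C)(C)C)c1cc(OC)c2c(c1)O[C@H](c1ccc(OC)cc1)[C@H]2c1cc(OC)cc(OC)c1 | intermediate
25 | (2S,3S)-6-chloro-3-[(2S,3S)-3-(3,5-dimethoxyphenyl)-4-methoxy-2-(4-methoxyphenyl)-2,3-dihydro-1-benzofuran-6-yl]-4-methoxy-2-(4-methoxyphenyl)-2,3-dihydro-1-benzofuran | COc1ccc([C@H]2Oc3cc(Cl)cc(OC)c3[C@@H]2c2cc(OC)c3c(c2)O[C@H](c2ccc(OC)cc2)[C@H]3c2cc(OC)cc(OC)c2)cc1 | intermediate
26 | 2,4-dimethoxybenzaldehyde | COc1ccc(C=O)c(OC)c1 | starting material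
27 | 2,4-dimethoxystyrene | COc1ccc(C=C)c(OC)c1 | intermediate
28 | (2S,3S)-6-[(E)-2-(2,4-dimethoxyphenyl)ethenyl]-3-[(2S,3S)-3-(3,5-dimethoxyphenyl)-4-methoxy-2-(4-methoxyphenyl)-2,3-dihydro-1-benzofuran-6-yl]-4-methoxy-2-(4-methoxyphenyl)-2,3-dihydro-1-benzofuran | COc1ccc([C@H]2Oc3cc(/C=C/c4ccc(OC)cc4OC)cc(OC)c3[C@@H]2c2cc(OC)c3c(c2)O[C@H](c2ccc(OC)cc2)[C@H]3c2cc(OC)cc(OC)c2)cc1 | intermediate
29 | CNP0186204.1, 4-[(E)-2-[(2S,3S)-3-[(2S,3S)-3-(3,5-dihydroxyphenyl)-4-hydroxy-2-(4-hydroxyphenyl)-2,3-dihydro-1-benzofuran-6-yl]-4-hydroxy-2-(4-hydroxyphenyl)-2,3-dihydro-1-benzofuran-6-yl]ethenyl]benzene-1,3-diol | Oc1ccc([C@H]2Oc3cc(/C=C/c4ccc(O)cc4O)cc(O)c3[C@@H]2c2cc(O)c3c(c2)O[C@H](c2ccc(O)cc2)[C@H]3c2cc(O)cc(O)c2)cc1 | target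

**Step count**
Total: 19 steps. Longest linear sequence: 18 steps (steps 1–16, 18 and 19; step 17 is a one-step side branch).

**Steps most likely to fail**

Step 9 (proposed new method). The C2' cation may lose the C3' proton to give a triarylethene, or be taken by phthalimide nitrogen, faster than the hindered silyl ether oxygen closes the ring. The radical may also abstract hydrogen or dimerise before it is oxidised, and closure may be poorly trans-selective. The fallback uses known chemistry and separates cation capture from ring closure. It sets out from 15, which is submitted to the established decarboxylative etherification with methanol as external nucleophile (N-aryl phenothiazine photocatalyst, LiBF4, MeCN/MeOH, blue LEDs). This should give the benzylic methyl ether tert-butyl{5-chloro-2-[(1S)-1-(3,5-dimethoxyphenyl)-2-methoxy-2-(4-methoxyphenyl)ethyl]-3-methoxyphenoxy}dimethylsilane F1 as a mixture of epimers. Fluoride (TBAF, THF) should then free the phenol 5-chloro-2-[(1S)-1-(3,5-dimethoxyphenyl)-2-methoxy-2-(4-methoxyphenyl)ethyl]-3-methoxyphenol F2, which cannot lactonise because no acyl group is left. Catalytic acid (TsOH, CH2Cl2) should ionise the 4-methoxybenzylic ether and close the ring by SN1 etherification under thermodynamic control, giving the trans isomer. The fallback comes back to the route at 16.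

Step 16 (proposed new method). The same processes can intervene in the larger substrate: elimination from the C2 cation, capture by phthalimide, or slow oxidation of the radical next to the bulky ring-B substituent. The fallback is the same known sequence. It sets out from 24, and decarboxylative etherification with methanol should give the methyl ether F3, (2S,3S)-6-[(1S)-1-[2-(tert-butyldimethylsilyloxy)-4-chloro-6-methoxyphenyl]-2-methoxy-2-(4-methoxyphenyl)ethyl]-3-(3,5-dimethoxyphenyl)-4-methoxy-2-(4-methoxyphenyl)-2,3-dihydro-1-benzofuran F3. Desilylation with TBAF should give the phenol 5-chloro-2-[(1S)-1-[(2S,3S)-3-(3,5-dimethoxyphenyl)-4-methoxy-2-(4-methoxyphenyl)-2,3-dihydro-1-benzofuran-6-yl]-2-methoxy-2-(4-methoxyphenyl)ethyl]-3-methoxyphenol F4. Acid-catalysed SN1 cyclisation should then close ring A trans; ring B, if it opens reversibly under the acid, re-closes to its trans form. The fallback comes back to the route at 25.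

Step 11. With the boronic acid now the limiting partner, protonolysis of the aryl–rhodium intermediate (net loss of boron) may outrun insertion into the coumarin, whose C4 is hindered by the peri methoxy group; facial control by the catalyst may also be incomplete on this larger aryl donor. The fallback separates C–C bond formation from creation of the stereocentre. It sets out from 17 and 6, which are joined by a palladium(II)-catalysed oxidative Heck reaction (Pd(OAc)2, 1,10-phenanthroline, O2, DMF) to give the 4-arylcoumarin 7-chloro-4-[(2S,3S)-3-(3,5-dimethoxyphenyl)-4-methoxy-2-(4-methoxyphenyl)-2,3-dihydro-1-benzofuran-6-yl]-5-methoxy-2H-chromen-2-one F5. Copper hydride-catalysed asymmetric conjugate reduction (Cu(OAc)2, the DTBM-SEGPHOS enantiomer that delivers 4S, diethoxymethylsilane, t-BuOH) should then set C4. The fallback comes back to the route at 18.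

**Further compounds**
F1 | step 9 | tert-butyl{5-chloro-2-[(1S)-1-(3,5-dimethoxyphenyl)-2-methoxy-2-(4-methoxyphenyl)ethyl]-3-methoxyphenoxy}dimethylsilane | COC(c1ccc(OC)cc1)[C@H](c1c(OC)cc(Cl)cc1O[Si](C)(C)C(C)(C)C)c1cc(OC)cc(OC)c1
F2 | step 9 | 5-chloro-2-[(1S)-1-(3,5-dimethoxyphenyl)-2-methoxy-2-(4-methoxyphenyl)ethyl]-3-methoxyphenol | COC(c1ccc(OC)cc1)[C@H](c1c(OC)cc(Cl)cc1O)c1cc(OC)cc(OC)c1
F3 | step 16 | (2S,3S)-6-[(1S)-1-[2-(tert-butyldimethylsilyloxy)-4-chloro-6-methoxyphenyl]-2-methoxy-2-(4-methoxyphenyl)ethyl]-3-(3,5-dimethoxyphenyl)-4-methoxy-2-(4-methoxyphenyl)-2,3-dihydro-1-benzofuran | COC(c1ccc(OC)cc1)[C@H](c1c(OC)cc(Cl)cc1O[Si](C)(C)C(C)(C)C)c1cc(OC)c2c(c1)O[C@H](c1ccc(OC)cc1)[C@H]2c1cc(OC)cc(OC)c1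
F4 | step 16 | 5-chloro-2-[(1S)-1-[(2S,3S)-3-(3,5-dimethoxyphenyl)-4-methoxy-2-(4-methoxyphenyl)-2,3-dihydro-1-benzofuran-6-yl]-2-methoxy-2-(4-methoxyphenyl)ethyl]-3-methoxyphenol | COC(c1ccc(OC)cc1)[C@H](c1c(OC)cc(Cl)cc1O)c1cc(OC)c2c(c1)O[C@H](c1ccc(OC)cc1)[C@H]2c1cc(OC)cc(OC)c1
F5 | step 11 | 7-chloro-4-[(2S,3S)-3-(3,5-dimethoxyphenyl)-4-methoxy-2-(4-methoxyphenyl)-2,3-dihydro-1-benzofuran-6-yl]-5-methoxy-2H-chromen-2-one | COc1cc(Cl)cc2oc(=O)cc(-c3cc(OC)c4c(c3)O[C@H](c3ccc(OC)cc3)[C@H]4c3cc(OC)cc(OC)c3)c12
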